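The number to hold on to is 0.050 M, the substrate charged.

| flask | substrate | temperature | time |
|---|---|---|---|
| north-east | 0.050 M | 25 °C | 25 d |
| south | 0.050 M | −25 °C | 25 d |
| east | 0.050 M | 0 °C | 25 d |

    substrate + substrate ⇌ target (K1 = 8.6 M⁻¹, k1 = 0.53 M⁻¹ h⁻¹, Ea1 = 68.0 kJ mol⁻¹, ΔH1 = −50.0 kJ mol⁻¹)
    target ⇌ isomer of the product (K2 = 0.43, k2 = 0.013 h⁻¹, Ea2 = 105 kJ mol⁻¹, ΔH2 = −52.0 kJ mol⁻¹)
    crystals ⇌ target, rate k3*(cs3 - [target]) while solid is left; crystals form when [target] > cs3 (cs3 = 23 mM, k3 = 1.3 h⁻¹)
    substrate → decomposition product (k4 = 7.1 × 10⁻⁵ h⁻¹, Ea4 = 126 kJ mol⁻¹)
    (constants at 25 °C)

- in percentages every species weighs as the substrate in it: one target or isomer of the product or crystals counts as two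
- for target the crystals are counted in
- two of one species on the left: rate k times its square, two consumed each time
- as a solid, counted per litre of solution: crystals
- constants are those at 25 °C; use the activation energies and enthalpies for any other temperature

- the best flask by amount of target, in percent of the substrate charged; "all alike" if 1.5 percentage points covers them all (north-east / south / east / all alike)
- amount of target at the end, in percent of the substrate charged, north-east
- amount of target at the end, in percent of the substrate charged, south
- amount of target at the end, in percent of the substrate charged, east

Which concentration sets the order of the rate? It is c(substrate), and it enters squared: the first step removes two substrate each time it runs, so c(substrate) falls at 2·k times its square, with k the rate constant of the first step at the flask's temperature.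

What does the square change? The half-life now belongs to the charge as well as to the step. In south, k is 0.00211 M⁻¹ h⁻¹, which gives 198 d for the quantity I carry: the charge half-life τ, one over 2·k·c(substrate) at the start, the time in which the forward first step alone halves the substrate. The fraction converted after time t is then t/(t+τ), the hyperbola of a step-growth conversion.

And south after 25 d? The fraction is 11.2%. One target counts as two substrate, so this is also my figure for target in south. Since τ exceeds the time, south stands under kinetic control.

You dropped the second step and the way back. Defend that. In south the forward second step has a half-life of 11300 d, far longer than 25 d. With the equilibrium constant of the first step at 501 M⁻¹ in south, the back rate at the end is 0.285% of the forward rate, hardly any.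

Then why not reckon the other flasks the same way? Their τ is 9.68 d in east and 0.786 d in north-east, both shorter than 25 d, so I do not drop the way back there, and my reckoning by hand stops at south.

The forecast names east as best, with 28% in north-east, 11.2% in south and 54.5% in east, holding that in east “isomerisation lags well behind its equilibrium”. Its south figure is the same as mine.

The run puts east first with 55.2%, against 28.2% in north-east and 11.2% in south, where τ of 198 d gave 11.2%. In south the first step by itself, both ways together, has a relaxation half-life of 76.3 d at the asked time, long against 25 d yet shorter than the 10900 d of the second step reckoned the same way. Left for 250 d, south reaches 54.7% and stands above east at 28.4%. A second flask, south in all but its charge of 0.020 M substrate, has τ of 494 d, so t/(t+τ) is 4.82%, and at the end that flask holds 4.81% of target.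

The constants used here are assumed; the run is a simulation.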